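Ring B of the flavone is disconnected across C1'–C2' and C5'–C6'. Its two adjacent oxygens at C3' and C4' correspond to the symmetric bis(silyl enol ether) of butane-2,3-dione. A single thermal [4+2] cycloaddition of that diene onto an ethynyl group at C2 of the chromone (rings A and C), followed by DDQ dehydrogenation in the same flask, therefore builds the whole catechol ring with its oxygens already capped and with no regiochemical question. The dienophile is a 2-ethynyl-5-hydroxychromone that already carries the 7-O-sulfate as its robust neopentyl diester, made from 2',4',6'-trihydroxyacetophenone and diethyl oxalate. Two mild deprotections finish the synthesis.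

Key step: step 8

Assumption: the target is taken as the free hydrogen sulfate as drawn; it is generated by cold protonation of the sodium salt formed in the last step and should be kept cold (all compounds of the route are achiral).

Step 1
Reactants: 1 2',4',6'-trihydroxyacetophenone (dried); 2 diethyl oxalate
Product: 4 ethyl 5,7-dihydroxy-4-oxo-4H-chromene-2-carboxylate, via diketo ester 3 (not isolated)
Conditions: NaOEt (6 equiv), EtOH, reflux; then conc. HCl, EtOH, reflux
Reagents that add atoms: none
Why: Crossed Claisen condensation of the methyl ketone enolate with the non-enolizable oxalate gives 3, and acid closes ring C by attack of an ortho OH on the 2-keto group and dehydration; the two ortho phenols are equivalent, so only one chromone can form.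

Step 2
Reactants: 5 neopentyl alcohol (2,2-dimethylpropan-1-ol)
Product: 6 neopentyl chlorosulfate (2,2-dimethylpropyl sulfurochloridate)
Conditions: SO2Cl2 (1.1 equiv), pyridine (1.1 equiv), Et2O, −78 °C to rt
Reagents that add atoms: sulfuryl chloride, O=S(=O)(Cl)Cl
Why: Alcoholysis of one S–Cl bond of sulfuryl chloride is the standard preparation of alkyl chlorosulfates, and the neopentyl carbon resists SN2 attack by the chloride set free.

Step 3
Reactants: 4 ethyl 5,7-dihydroxy-4-oxo-4H-chromene-2-carboxylate; 6 neopentyl chlorosulfate
Product: 7 ethyl 5-hydroxy-7-[(neopentyloxy)sulfonyloxy]-4-oxo-4H-chromene-2-carboxylate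
Conditions: NaN(SiMe3)2 (1.05 equiv), THF–DMPU, −78 °C; then 6 (1.1 equiv), −78 to 0 °C
Reagents that add atoms: none
Why: O-Sulfonylation of a phenoxide with an alkyl chlorosulfate should be site-selective, because one equivalent of base ionizes only the acidic, unchelated 7-OH while the 5-OH stays hydrogen-bonded to the C4 carbonyl.

Step 4
Reactants: 7 ethyl 5-hydroxy-7-[(neopentyloxy)sulfonyloxy]-4-oxo-4H-chromene-2-carboxylate
Product: 8 5-hydroxy-2-(hydroxymethyl)-4-oxo-4H-chromen-7-yl neopentyl sulfate
Conditions: NaBH4 (1.5 equiv), MeOH–THF, 0 °C; aq. NH4Cl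
Reagents that add atoms: none
Why: Chemoselective borohydride reduction of the electron-poor 2-carboxylate (an alkoxyacrylate ester activated like an α-keto ester), as known for chromone-2-carboxylates, should leave the C4 carbonyl (a vinylogous ester) and the sulfate diester untouched.

Step 5
Reactants: 8 5-hydroxy-2-(hydroxymethyl)-4-oxo-4H-chromen-7-yl neopentyl sulfate
Product: 9 2-formyl-5-hydroxy-4-oxo-4H-chromen-7-yl neopentyl sulfate
Conditions: Dess–Martin periodinane (1.2 equiv), CH2Cl2, 0 °C to rt
Reagents that add atoms: none
Why: Dess–Martin oxidation of a primary allylic alcohol to the aldehyde runs under near-neutral conditions that the chelated, electron-poor 5-OH and the sulfate diester should tolerate.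

Step 6
Reactants: 9 2-formyl-5-hydroxy-4-oxo-4H-chromen-7-yl neopentyl sulfate
Product: 10 2-ethynyl-5-hydroxy-4-oxo-4H-chromen-7-yl neopentyl sulfate
Conditions: Ohira–Bestmann reagent (1.3 equiv), K2CO3 (2.5 equiv), MeOH, 0 °C to rt; aq. NH4Cl
Reagents that add atoms: dimethyl (1-diazo-2-oxopropyl)phosphonate, CC(=O)C(=[N+]=[N-])P(=O)(OC)OC
Why: Seyferth–Gilbert homologation in the Ohira–Bestmann variant: methanolysis of the reagent gives the diazomethylphosphonate anion, which olefinates the aldehyde, and loss of N2 with a 1,2-hydrogen shift delivers the terminal alkyne.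

Step 7
Reactants: 11 butane-2,3-dione
Product: 12 2,3-bis(trimethylsilyloxy)buta-1,3-diene
Conditions: Me3SiOSO2CF3 (2.2 equiv), Et3N (2.6 equiv), Et2O, 0 °C to rt; distillation under reduced pressure
Reagents that add atoms: trimethylsilyl trifluoromethanesulfonate, C[Si](C)(C)OS(=O)(=O)C(F)(F)F
Why: Double silyl enol ether formation by soft enolization with amine and silyl triflate; the two methyl groups are the only enolizable positions, so only the 2,3-dioxygenated diene can result.

Step 8
Reactants: 10 2-ethynyl-5-hydroxy-4-oxo-4H-chromen-7-yl neopentyl sulfate; 12 2,3-bis(trimethylsilyloxy)buta-1,3-diene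
Product: 14 2-[3,4-bis(trimethylsilyloxy)phenyl]-5-hydroxy-4-oxo-4H-chromen-7-yl neopentyl sulfate, via cyclohexa-1,4-diene cycloadduct 13 (not isolated)
Conditions: 12 (4 equiv), BHT (cat.), toluene, 120 °C, sealed tube; evaporate excess 12 under vacuum; DDQ (1.05 equiv), toluene, 0 °C to rt; filter off the hydroquinone, concentrate, use crude
Reagents that add atoms: none
Why: Proposed new method: a concerted, suprafacial, normal-electron-demand [4+2] cycloaddition in which the s-cis bis(silyloxy)diene 12 (raised HOMO) adds across the terminal alkyne of 10, whose LUMO is lowered by conjugation through C2=C3 to the C4 carbonyl and by the 5-OH to C4=O hydrogen bond, should give the 1,4-cyclohexadiene 13; DDQ then takes hydride from a doubly allylic CH2 (C2' or C5'), the cation being stabilized by the neighbouring silyloxy group, and proton loss aromatizes ring B. The closest known reaction type is the cycloaddition of 2,3-bis(trimethylsilyloxy)butadiene with acetylenic esters and ketones followed by dehydrogenation to catechol bis(silyl ethers); a 2-alkynylchromone has not served as the 2π partner. Ring B is closed as a six-membered carbocycle by intermolecular [4+2] annulation, the four diene carbons becoming C2' to C5' and the two alkyne carbons C1' and C6'. No stereocentre is created, and the two sp3 carbons of 13 disappear on oxidation. The step needs site selectivity for the alkyne over the C2=C3 bond of ring C, which is secured because that alkene is trisubstituted and deactivated by donation from O1, while the twofold symmetry of 12 removes any regiochemical issue. Excess diene is stripped before DDQ is added so that the oxidant meets only 13, and the catechol stays silylated so that DDQ cannot oxidize it to an o-quinone.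

Step 9
Reactants: 14 2-[3,4-bis(trimethylsilyloxy)phenyl]-5-hydroxy-4-oxo-4H-chromen-7-yl neopentyl sulfate
Product: 15 2-(3,4-dihydroxyphenyl)-5-hydroxy-4-oxo-4H-chromen-7-yl neopentyl sulfate
Conditions: MeOH–CH2Cl2, citric acid (cat.), rt
Reagents that add atoms: none
Why: Mild acid-catalysed methanolysis (Si–O solvolysis) of the labile aryl trimethylsilyl ethers, including any partly desilylated material from step 8, should free the catechol while the neopentyl sulfate diester, stable even to CF3CO2H, is untouched.

Step 10
Reactants: 15 2-(3,4-dihydroxyphenyl)-5-hydroxy-4-oxo-4H-chromen-7-yl neopentyl sulfate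
Product: 16 luteolin 7-sulfate (2-(3,4-dihydroxyphenyl)-5-hydroxy-4-oxo-4H-chromen-7-yl hydrogen sulfate)
Conditions: NaN3 (2 equiv), DMF, 70 °C; then 1 M HCl to pH 2, 0 °C; C18 reversed-phase desalting
Reagents that add atoms: none
Why: SN2 dealkylation by azide at the neopentyl CH2 with the sulfate monoanion as leaving group is the standard unmasking of neopentyl-protected sulfates; azide is too weakly basic to ionize the catechol, and cold protonation of the sodium salt gives the hydrogen sulfate.

Compound list
1 | 2',4',6'-trihydroxyacetophenone | CC(=O)c1c(O)cc(O)cc1O | starting material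
2 | diethyl oxalate | CCOC(=O)C(=O)OCC | starting material
3 | ethyl 2,4-dioxo-4-(2,4,6-trihydroxyphenyl)butanoate (diketo ester formed in the flask in step 1) | CCOC(=O)C(=O)CC(=O)c1c(O)cc(O)cc1O | intermediate
4 | ethyl 5,7-dihydroxy-4-oxo-4H-chromene-2-carboxylate | CCOC(=O)c1cc(=O)c2c(O)cc(O)cc2o1 | intermediate
5 | neopentyl alcohol | CC(C)(C)CO | starting material
6 | neopentyl chlorosulfate | CC(C)(C)COS(=O)(=O)Cl | intermediate
7 | ethyl 5-hydroxy-7-[(neopentyloxy)sulfonyloxy]-4-oxo-4H-chromene-2-carboxylate | CCOC(=O)c1cc(=O)c2c(O)cc(OS(=O)(=O)OCC(C)(C)C)cc2o1 | intermediate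
8 | 5-hydroxy-2-(hydroxymethyl)-4-oxo-4H-chromen-7-yl neopentyl sulfate | OCc1cc(=O)c2c(O)cc(OS(=O)(=O)OCC(C)(C)C)cc2o1 | intermediate
9 | 2-formyl-5-hydroxy-4-oxo-4H-chromen-7-yl neopentyl sulfate | O=Cc1cc(=O)c2c(O)cc(OS(=O)(=O)OCC(C)(C)C)cc2o1 | intermediate
10 | 2-ethynyl-5-hydroxy-4-oxo-4H-chromen-7-yl neopentyl sulfate | C#Cc1cc(=O)c2c(O)cc(OS(=O)(=O)OCC(C)(C)C)cc2o1 | intermediate
11 | butane-2,3-dione | CC(=O)C(C)=O | starting material
12 | 2,3-bis(trimethylsilyloxy)buta-1,3-diene | C=C(O[Si](C)(C)C)C(=C)O[Si](C)(C)C | intermediate
13 | 2-[4,5-bis(trimethylsilyloxy)cyclohexa-1,4-dien-1-yl]-5-hydroxy-4-oxo-4H-chromen-7-yl neopentyl sulfate (cycloadduct formed in the flask in step 8) | C[Si](C)(C)OC1=C(O[Si](C)(C)C)CC(c2cc(=O)c3c(O)cc(OS(=O)(=O)OCC(C)(C)C)cc3o2)=CC1 | intermediate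
14 | 2-[3,4-bis(trimethylsilyloxy)phenyl]-5-hydroxy-4-oxo-4H-chromen-7-yl neopentyl sulfate | O=c1cc(-c2ccc(O[Si](C)(C)C)c(O[Si](C)(C)C)c2)oc2cc(OS(=O)(=O)OCC(C)(C)C)cc(O)c12 | intermediate
15 | 2-(3,4-dihydroxyphenyl)-5-hydroxy-4-oxo-4H-chromen-7-yl neopentyl sulfate | O=c1cc(-c2ccc(O)c(O)c2)oc2cc(OS(=O)(=O)OCC(C)(C)C)cc(O)c12 | intermediate
16 | luteolin 7-sulfate | O=c1cc(-c2ccc(O)c(O)c2)oc2cc(OS(=O)(=O)O)cc(O)c12 | target

Total step count: 10 (eight on the main line, plus one step each for reagents 6 and 12).
Longest linear sequence: 8 steps (1 → 4 → 7 → 8 → 9 → 10 → 14 → 15 → 16; steps 1, 3, 4, 5, 6, 8, 9, 10).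

Steps most likely to fail

1. Step 8 (the proposed new method). The alkyne is activated only through a vinylogous ester, so the cycloaddition may be slower than thermal decay of the diene or its protodesilylation by the 5-OH. Premature loss of a silyl group while oxidant is still present could also let ring B be over-oxidized. The fallback brings ring B in preformed by known flavone chemistry and sets out from 1. 3,4-Bis(benzyloxy)benzoyl chloride F1, made from the commercial acid with oxalyl chloride and catalytic DMF, should C-acylate the polyanion of 1 (LiN(SiMe3)2, 5 equiv, THF, −78 °C to rt). This gives 1-[3,4-bis(benzyloxy)phenyl]-3-(2,4,6-trihydroxyphenyl)propane-1,3-dione F2, which is cyclodehydrated (AcOH, cat. H2SO4, 95 °C) to 3',4'-di-O-benzylluteolin F3. Selective 7-O-sulfation with 6 under the conditions of step 3 should give 2-[3,4-bis(benzyloxy)phenyl]-5-hydroxy-4-oxo-4H-chromen-7-yl neopentyl sulfate F4. Hydrogenolysis of the benzyl ethers (H2, palladium on carbon (Pd/C), EtOAc–THF) then comes back to the route at 15, before step 10.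

2. Step 6. Basic methanol may cleave the sulfate diester by methoxide attack at sulfur, or methoxide may add to the pyrone ring or to the conjugated alkyne once it has formed. The fallback adds the carbon by Wittig halomethylenation in an aprotic medium and sets out from 9. Ph3P=CHBr, from (bromomethyl)triphenylphosphonium bromide and KOtBu in THF at −78 °C (one extra equivalent of base for the 5-OH), should give 2-[(Z)-2-bromoethenyl]-5-hydroxy-4-oxo-4H-chromen-7-yl neopentyl sulfate F5. Further KOtBu in the same flask dehydrobrominates it (anti elimination) and the sequence comes back at 10.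

3. Step 10. Azide may attack sulfur and expel the chromon-7-olate instead of attacking the neopentyl carbon, and the free hydrogen sulfate may hydrolyse during acidification. Neopentyl azide is volatile and should be kept in solution. The fallback introduces the sulfate unprotected and sets out from 1, passing through 3',4'-di-O-benzylluteolin F3 as made in the fallback to step 8. SO3·pyridine in pyridine–DMF should sulfate only the unchelated 7-OH, giving 2-[3,4-bis(benzyloxy)phenyl]-5-hydroxy-4-oxo-4H-chromen-7-yl hydrogen sulfate F6. Hydrogenolysis (H2, palladium on carbon (Pd/C), MeOH) and cold acidification come back to the route at 16.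

Further compounds
F1 | step 8 | 3,4-bis(benzyloxy)benzoyl chloride | O=C(Cl)c1ccc(OCc2ccccc2)c(OCc2ccccc2)c1
F2 | step 8 | 1-[3,4-bis(benzyloxy)phenyl]-3-(2,4,6-trihydroxyphenyl)propane-1,3-dione | O=C(CC(=O)c1c(O)cc(O)cc1O)c1ccc(OCc2ccccc2)c(OCc2ccccc2)c1
F3 | step 8 | 3',4'-di-O-benzylluteolin (2-[3,4-bis(benzyloxy)phenyl]-5,7-dihydroxy-4H-chromen-4-one) | O=c1cc(-c2ccc(OCc3ccccc3)c(OCc3ccccc3)c2)oc2cc(O)cc(O)c12
F4 | step 8 | 2-[3,4-bis(benzyloxy)phenyl]-5-hydroxy-4-oxo-4H-chromen-7-yl neopentyl sulfate | O=c1cc(-c2ccc(OCc3ccccc3)c(OCc3ccccc3)c2)oc2cc(OS(=O)(=O)OCC(C)(C)C)cc(O)c12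
F5 | step 6 | 2-[(Z)-2-bromoethenyl]-5-hydroxy-4-oxo-4H-chromen-7-yl neopentyl sulfate | Br/C=C\c1cc(=O)c2c(O)cc(OS(=O)(=O)OCC(C)(C)C)cc2o1
F6 | step 10 | 2-[3,4-bis(benzyloxy)phenyl]-5-hydroxy-4-oxo-4H-chromen-7-yl hydrogen sulfate | O=c1cc(-c2ccc(OCc3ccccc3)c(OCc3ccccc3)c2)oc2cc(OS(=O)(=O)O)cc(O)c12
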